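**Plan**

1. Retrosynthesis: the C5–CHO bond is cut first (an aryl bromide stands in for the aldehyde), the furan C2=C3 bond is taken back to the dihydro level, and then C2–C3 and O1–C2 of ring B (the furan; ring A is the benzo ring, ring C the trimethoxyphenyl ring) are cut together.
2. Enabling feature: C2 is bonded to both C3 and O1, so it can arrive as one benzylic sulfonium-ylide carbon, nucleophilic toward C3 and then electrophilic toward O1; O1, C7a, C3a and C3 with its methyl group form an ethylidene ortho-quinone methide.
3. Forward: rings A and C are bought; ring A is elaborated to sulfone 5 (steps 1–3) and ring C to sulfonium salt 8 (steps 4–5); step 6 closes ring B, step 7 aromatises it, and step 8 converts C5–Br into C5–CHO.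
4. Stereochemistry: the target has none; C2 and C3 of dihydrobenzofuran 12 arise racemic and trans in step 6 and are erased in step 7, and the stereocentres of 3 and 5 vanish when the quinone methide forms.

Key step: step 6

Remark: racemic compounds are written without wedges or as one enantiomer; the quinone methide is written as its (E)-isomer, a geometry that has no bearing on the outcome.

**Step 1**
Reactants: 1 1-(2-hydroxy-3-methoxyphenyl)ethanone
Product: 2 1-(5-bromo-2-hydroxy-3-methoxyphenyl)ethanone
Conditions: NBS (1.05 equiv), MeCN, 0 °C to rt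
Reagents that add atoms: N-bromosuccinimide, O=C1CCC(=O)N1Br
Why: Electrophilic aromatic bromination should go to C5, which is para to the hydroxyl group and meta to the acetyl group, while the ketone methyl group is not brominated under these neutral conditions.

**Step 2**
Reactants: 2 1-(5-bromo-2-hydroxy-3-methoxyphenyl)ethanone
Product: 3 racemic 4-bromo-2-(1-hydroxyethyl)-6-methoxyphenol
Conditions: NaBH4, MeOH, 0 °C; then 1 M HCl to pH 6
Reagents that add atoms: none
Why: Hydride reduction of an aryl ketone with NaBH4 leaves the aryl bromide and ethers untouched and gives a racemic carbinol centre that becomes trigonal again in step 6.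

**Step 3**
Reactants: 3 racemic 4-bromo-2-(1-hydroxyethyl)-6-methoxyphenol; 4 sodium 4-methylbenzenesulfinate
Product: 5 racemic 4-bromo-2-methoxy-6-[1-(4-methylphenylsulfonyl)ethyl]phenol
Conditions: 4 (1.5 equiv), HCO2H/H2O (1:1), rt to 40 °C
Reagents that add atoms: sodium 4-methylbenzenesulfinate (compound 4), Cc1ccc(S(=O)[O-])cc1.[Na+]
Why: Acid-promoted SN1-type substitution of a 2-hydroxybenzylic alcohol, in which the ortho-hydroxyl group assists ionisation and the ambident sulfinate bonds through sulfur to give the more stable sulfone, racemic at the benzylic carbon.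

**Step 4**
Reactants: 6 3,4,5-trimethoxybenzyl alcohol
Product: 7 5-(bromomethyl)-1,2,3-trimethoxybenzene
Conditions: PBr3 (0.4 equiv), CH2Cl2, 0 °C
Reagents that add atoms: phosphorus tribromide, BrP(Br)Br
Why: Bromination of a primary benzylic alcohol with PBr3 is an SN2 displacement after activation of oxygen on phosphorus, and the aryl methyl ethers are inert at 0 °C.

**Step 5**
Reactants: 7 5-(bromomethyl)-1,2,3-trimethoxybenzene
Product: 8 dimethyl(3,4,5-trimethoxybenzyl)sulfonium bromide
Conditions: Me2S (3 equiv), acetone, rt, dark; salt collected by filtration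
Reagents that add atoms: dimethyl sulfide, CSC
Why: SN2 S-alkylation of dimethyl sulfide by a reactive benzylic bromide, driven to completion because the sulfonium salt crystallises from acetone.

**Step 6**
Reactants: 5 racemic 4-bromo-2-methoxy-6-[1-(4-methylphenylsulfonyl)ethyl]phenol; 8 dimethyl(3,4,5-trimethoxybenzyl)sulfonium bromide
Product: 12 racemic trans-(2R*,3R*)-5-bromo-7-methoxy-3-methyl-2-(3,4,5-trimethoxyphenyl)-2,3-dihydro-1-benzofuran, via ortho-quinone methide 9 (not isolated), via sulfonium ylide 10 (not isolated), via phenoxide–sulfonium betaine 11 (not isolated)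
Conditions: 8 (1.5 equiv), Cs2CO3 (3 equiv), MeCN, 0 °C to rt
Reagents that add atoms: none
Why: Cs2CO3 deprotonates the phenol of 5, whose phenoxide expels 4-methylbenzenesulfinate in an E1cB-type 1,4-elimination to release quinone methide 9, while the same base reversibly deprotonates 8 at its benzylic carbon to give ylide 10. The ylide carbon adds to the exocyclic carbon of 9 in a vinylogous conjugate addition that forms C2–C3 and restores the aromatic phenoxide in betaine 11, and this phenoxide then displaces dimethyl sulfide from the benzylic carbon to form O1–C2. The closest known reaction type is the formal (4+1) annulation of ortho-quinone methides released from 2-(1-sulfonylalkyl)phenols with sulfur ylides, in which semi-stabilised benzylic ylides are the less usual partners. Ring B closes in a 5-exo-tet mode by intramolecular SN2 substitution. C3 is created in the addition and C2 is fixed by inversion in the closure, and because the betaine that places aryl and methyl apart closes faster the trans isomer is expected, racemic since nothing chiral is present, with both centres erased in step 7. The step needs the ylide to intercept 9 faster than 9 dimerises and needs a partner free of carbonyl groups, which the slow heterogeneous release of 9 in the presence of excess 8 and the bromine at the future formyl carbon respectively secure, since an aldehyde would be epoxidised by the ylide in a Corey–Chaykovsky reaction.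

**Step 7**
Reactants: 12 racemic trans-5-bromo-7-methoxy-3-methyl-2-(3,4,5-trimethoxyphenyl)-2,3-dihydro-1-benzofuran
Product: 13 5-bromo-7-methoxy-3-methyl-2-(3,4,5-trimethoxyphenyl)-1-benzofuran
Conditions: DDQ (1.5 equiv), dry 1,4-dioxane, reflux
Reagents that add atoms: none
Why: DDQ dehydrogenation by hydride abstraction from C2, which is benzylic to the electron-rich ring C and alpha to O1, followed by loss of the C3 proton, should give the aromatic furan and remove both stereocentres.

**Step 8**
Reactants: 13 5-bromo-7-methoxy-3-methyl-2-(3,4,5-trimethoxyphenyl)-1-benzofuran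
Product: 16 7-methoxy-3-methyl-2-(3,4,5-trimethoxyphenyl)-1-benzofuran-5-carbaldehyde (ocophyllal B), via aryllithium 14 (not isolated), via lithium aminoalkoxide 15 (not isolated)
Conditions: n-BuLi (1.1 equiv), THF, −78 °C; DMF (3 equiv), −78 °C to 0 °C; 1 M HCl
Reagents that add atoms: N,N-dimethylformamide, CN(C)C=O
Why: Bromine–lithium exchange followed by formylation with DMF (Bouveault aldehyde synthesis) should be clean because C2 and C3 carry no acidic hydrogen and aminoalkoxide 15 resists a second addition until acidic work-up releases the aldehyde.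

**Compound list**

1 | 1-(2-hydroxy-3-methoxyphenyl)ethanone | COc1cccc(C(C)=O)c1O | starting material
2 | 1-(5-bromo-2-hydroxy-3-methoxyphenyl)ethanone | COc1cc(Br)cc(C(C)=O)c1O | intermediate
3 | racemic 4-bromo-2-(1-hydroxyethyl)-6-methoxyphenol | COc1cc(Br)cc(C(C)O)c1O | intermediate
4 | sodium 4-methylbenzenesulfinate | Cc1ccc(S(=O)[O-])cc1.[Na+] | starting material
5 | racemic 4-bromo-2-methoxy-6-[1-(4-methylphenylsulfonyl)ethyl]phenol | COc1cc(Br)cc(C(C)S(=O)(=O)c2ccc(C)cc2)c1O | intermediate
6 | 3,4,5-trimethoxybenzyl alcohol | COc1cc(CO)cc(OC)c1OC | starting material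
7 | 5-(bromomethyl)-1,2,3-trimethoxybenzene | COc1cc(CBr)cc(OC)c1OC | intermediate
8 | dimethyl(3,4,5-trimethoxybenzyl)sulfonium bromide | C[S+](C)Cc1cc(OC)c(OC)c(OC)c1.[Br-] | intermediate
9 | (E)-4-bromo-6-ethylidene-2-methoxycyclohexa-2,4-dien-1-one (ortho-quinone methide) | C/C=C1\C=C(Br)C=C(OC)C1=O | intermediate (not isolated)
10 | dimethylsulfonium (3,4,5-trimethoxyphenyl)methylide | C[S+](C)[CH-]c1cc(OC)c(OC)c(OC)c1 | intermediate (not isolated)
11 | racemic 4-bromo-2-[(1S*,2R*)-1-(dimethylsulfonio)-1-(3,4,5-trimethoxyphenyl)propan-2-yl]-6-methoxyphenolate (betaine, one enantiomer drawn) | C[C@H](c1cc(Br)cc(OC)c1[O-])[C@H]([S+](C)C)c1cc(OC)c(OC)c(OC)c1 | intermediate (not isolated)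
12 | racemic trans-(2R*,3R*)-5-bromo-7-methoxy-3-methyl-2-(3,4,5-trimethoxyphenyl)-2,3-dihydro-1-benzofuran (one enantiomer drawn) | C[C@H]1[C@H](c2cc(OC)c(OC)c(OC)c2)Oc2c(OC)cc(Br)cc21 | intermediate
13 | 5-bromo-7-methoxy-3-methyl-2-(3,4,5-trimethoxyphenyl)-1-benzofuran | COc1cc(-c2oc3c(OC)cc(Br)cc3c2C)cc(OC)c1OC | intermediate
14 | [7-methoxy-3-methyl-2-(3,4,5-trimethoxyphenyl)-1-benzofuran-5-yl]lithium | [Li]c1cc(OC)c2oc(-c3cc(OC)c(OC)c(OC)c3)c(C)c2c1 | intermediate (not isolated)
15 | racemic lithium (dimethylamino)[7-methoxy-3-methyl-2-(3,4,5-trimethoxyphenyl)-1-benzofuran-5-yl]methanolate | [Li+].[O-]C(N(C)C)c1cc(OC)c2oc(-c3cc(OC)c(OC)c(OC)c3)c(C)c2c1 | intermediate (not isolated)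
16 | 7-methoxy-3-methyl-2-(3,4,5-trimethoxyphenyl)-1-benzofuran-5-carbaldehyde (ocophyllal B) | COc1cc(-c2oc3c(OC)cc(C=O)cc3c2C)cc(OC)c1OC | target

**Step count**

Total: 8 steps. Longest linear sequence: 6 steps (steps 1, 2, 3, 6, 7, 8); the second branch (steps 4, 5) joins at step 6.

**Steps most likely to fail, with fallbacks**

Step 6. The quinone methide may be lost to self-dimerisation by hetero-Diels–Alder reaction. The phenoxide of 5 may be O-benzylated by the sulfonium salt before sulfinate leaves. The ylide may undergo a Sommelet–Hauser rearrangement instead of adding.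

The fallback sets out from alcohol 3 and returns at benzofuran 13, so it also makes step 7 unnecessary. Heating 3 with triphenylphosphine hydrobromide in MeCN should give racemic [1-(5-bromo-2-hydroxy-3-methoxyphenyl)ethyl]triphenylphosphonium bromide F1. Treatment of F1 with 3,4,5-trimethoxybenzoyl chloride and Et3N in toluene at reflux should acylate the phenol to give racemic {1-[5-bromo-3-methoxy-2-(3,4,5-trimethoxybenzoyloxy)phenyl]ethyl}triphenylphosphonium bromide F2. In the same flask F2 is deprotonated at the phosphorus-bearing carbon and closes by intramolecular Wittig reaction onto the ester carbonyl. O1–C2 then comes from the acylation and C2=C3 from the olefination.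

Step 7. Hydride abstraction may be slow because ring A carries bromine, and long heating invites oxidation at the 3-methyl group of the product.

The fallback sets out from 12 and returns at 13. It replaces hydride abstraction by radical halogenation and elimination. NBS with catalytic AIBN in PhCF3 at 80 °C should brominate the doubly activated C2–H to give 2,5-dibromo-7-methoxy-3-methyl-2-(3,4,5-trimethoxyphenyl)-2,3-dihydro-1-benzofuran F3. Adding Et3N should make F3 lose hydrogen bromide across C2–C3.

Step 3. The ionised benzylic position may alkylate a second phenol ring (Friedel–Crafts oligomerisation) or be captured by sulfinate through oxygen, and the sulfinic acid may disproportionate on warming.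

The fallback sets out from 3 and returns at sulfone 5. Acid-catalysed thioetherification with 4-methylbenzenethiol (catalytic TsOH·H2O, CH2Cl2, rt) should give racemic 4-bromo-2-methoxy-6-[1-(4-methylphenylsulfanyl)ethyl]phenol F4, since the thiol is a better and unambiguous sulfur nucleophile. Oxidation of F4 with mCPBA (2.2 equiv, CH2Cl2, 0 °C) should then give 5.

**Further compounds**

F1 | step 6 | racemic [1-(5-bromo-2-hydroxy-3-methoxyphenyl)ethyl]triphenylphosphonium bromide | CC(c1cc(Br)cc(OC)c1O)[P+](c1ccccc1)(c1ccccc1)c1ccccc1.[Br-]
F2 | step 6 | racemic {1-[5-bromo-3-methoxy-2-(3,4,5-trimethoxybenzoyloxy)phenyl]ethyl}triphenylphosphonium bromide | CC(c1cc(Br)cc(OC)c1OC(=O)c1cc(OC)c(OC)c(OC)c1)[P+](c1ccccc1)(c1ccccc1)c1ccccc1.[Br-]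
F3 | step 7 | 2,5-dibromo-7-methoxy-3-methyl-2-(3,4,5-trimethoxyphenyl)-2,3-dihydro-1-benzofuran (mixture of diastereomers) | CC1c2cc(Br)cc(OC)c2OC1(Br)c1cc(OC)c(OC)c(OC)c1
F4 | step 3 | racemic 4-bromo-2-methoxy-6-[1-(4-methylphenylsulfanyl)ethyl]phenol | COc1cc(Br)cc(C(C)Sc2ccc(C)cc2)c1O
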